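**Retrosynthetic overview**
1. Target 12 comes from 11 by hydrogenolysis of the two benzyl ethers, and 11 from 5-bromoflavone 9 by copper-catalysed exchange of C5–Br for C5–OH next to the C4 carbonyl.
2. Bromoflavone 9 is disconnected at O1–C8a of ring C: the enol oxygen of 1,3-diketone 7 displaces one ortho bromine under CuI/K2CO3.
3. Diketone 7 is disconnected at C3–C4 into aroyl chloride 3 and the lithium enolate of acetophenone 4; chloride 3 comes from 3,4,5-trimethoxybenzoic acid 1 by twofold ortho-bromination and chlorination.
4. The feature carrying the plan: ring A is a 3,4,5-trimethoxybenzoyl unit (methoxy groups at C6, C7, C8; acyl carbon C4 on C4a) whose two ortho carbons, C5 and C8a, both bear oxygen and are mirror-related, so two equivalent bromines serve as the ring-closure site and as the latent 5-OH.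
5. Ring order: rings A and B are bought; ring C (the pyranone) is the only ring formed, in step 4.

Key step: step 4

Assumption: 1-[3,4-bis(benzyloxy)phenyl]ethanone 4 is taken as a purchasable building block.

**Step 1**
Reactants: 1 3,4,5-trimethoxybenzoic acid
Product: 2 2,6-dibromo-3,4,5-trimethoxybenzoic acid
Conditions: Br2 (2.5 equiv), AcOH, rt → 60 °C; aq. NaHSO3
Reagents that add atoms: bromine, BrBr
Why: Electrophilic aromatic bromination; C2 and C6 are the only ring CH positions and each is ortho to one methoxy group and para to another, so twofold substitution can give only 2.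

**Step 2**
Reactants: 2 2,6-dibromo-3,4,5-trimethoxybenzoic acid
Product: 3 2,6-dibromo-3,4,5-trimethoxybenzoyl chloride
Conditions: (COCl)2 (1.5 equiv), DMF (cat.), CH2Cl2, 0 °C → rt; evaporate, use crude
Reagents that add atoms: oxalyl chloride, ClC(=O)C(=O)Cl
Why: Acid chloride formation through the chloroiminium salt from DMF, which activates even a doubly ortho-substituted acid under neutral conditions that leave the methyl ethers and aryl bromides untouched.

**Step 3**
Reactants: 3 2,6-dibromo-3,4,5-trimethoxybenzoyl chloride; 4 1-[3,4-bis(benzyloxy)phenyl]ethanone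
Product: 7 1-[3,4-bis(benzyloxy)phenyl]-3-(2,6-dibromo-3,4,5-trimethoxyphenyl)propane-1,3-dione, via lithium enolate 5 (not isolated), via lithium diketonate 6 (not isolated)
Conditions: 4, LiN(SiMe3)2 (2.2 equiv), THF, −78 °C; then 3 in THF, −78 → 0 °C; 1 M HCl
Reagents that add atoms: none
Why: Claisen-type C-acylation of a lithium ketone enolate by an aroyl chloride; the second equivalent of base turns the more acidic product into diketonate 6 and so drives the reaction, and ring A has no hydrogen, so no aryne or ring metalation can interfere.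

**Step 4**
Reactants: 7 1-[3,4-bis(benzyloxy)phenyl]-3-(2,6-dibromo-3,4,5-trimethoxyphenyl)propane-1,3-dione
Product: 9 2-[3,4-bis(benzyloxy)phenyl]-5-bromo-6,7,8-trimethoxy-4H-chromen-4-one, via potassium enolate 8 (not isolated)
Conditions: CuI (10 mol %), K2CO3 (2 equiv), dry DMF, 100 °C, N2
Reagents that add atoms: none
Why: K2CO3 converts 7 into its chelating Z-enolate 8, which binds monovalent copper as an O,O-ligand and places the metal beside an ortho C–Br bond; oxidative addition should give an aryl trivalent copper enolate held in a seven-membered cupracycle, and C–O reductive elimination then forms O1–C8a and returns monovalent copper. This is an intramolecular Ullmann ether synthesis with an enol oxygen as nucleophile, the established copper- or base-mediated closure of 1-(2-haloaryl)-1,3-diketones to flavones, and the ortho acyl group accelerates it; an uncatalysed addition–elimination at C8a would lead to the same product. Ring C closes as a six-membered ring by attack of the distal enol oxygen on the ipso carbon C8a, formally 6-endo-trig with respect to the C4a=C8a bond in the addition–elimination picture. No stereocentre is formed. The step needs O- over C-arylation and one regiochemistry: attack by C3 or by the proximal carbonyl oxygen would require a four-membered ring, and the two bromines are related by the mirror plane through C1 and C4 of the aryl group, so either closure gives the same bromoflavone 9. Only one nucleophile is present, so the second bromine should survive at C5 as the handle for the last oxygen.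

**Step 5**
Reactants: 9 2-[3,4-bis(benzyloxy)phenyl]-5-bromo-6,7,8-trimethoxy-4H-chromen-4-one
Product: 11 2-[3,4-bis(benzyloxy)phenyl]-5-hydroxy-6,7,8-trimethoxy-4H-chromen-4-one, via potassium phenolate 10 (not isolated)
Conditions: CuI (10 mol %), 1,10-phenanthroline (20 mol %), KOH (4 equiv), DMSO/H2O (1:1), 100 °C, Ar; then 2 M HCl; crude in AcOH, H2SO4 (cat.), 60 °C
Reagents that add atoms: potassium hydroxide, [K+].[OH-]
Why: Ullmann-type copper-catalysed hydroxylation of an aryl bromide, assisted by chelation of copper to the peri C4 carbonyl; if hydroxide opens the pyranone at C2, the acid treatment recloses it, and because ring A is symmetric only the same flavone can re-form.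

**Step 6**
Reactants: 11 2-[3,4-bis(benzyloxy)phenyl]-5-hydroxy-6,7,8-trimethoxy-4H-chromen-4-one
Product: 12 sideritiflavone, 2-(3,4-dihydroxyphenyl)-5-hydroxy-6,7,8-trimethoxy-4H-chromen-4-one
Conditions: H2 (1 atm), 10% Pd/C, THF/MeOH (1:1), rt
Reagents that add atoms: none
Why: Catalytic hydrogenolysis of aryl benzyl ethers; the methyl ethers and the conjugated C2=C3 bond of the flavone should be inert at ambient pressure and temperature if the reaction is stopped at full debenzylation.

**Compound list**
1 | 3,4,5-trimethoxybenzoic acid | COc1cc(C(=O)O)cc(OC)c1OC | starting material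
2 | 2,6-dibromo-3,4,5-trimethoxybenzoic acid | COc1c(OC)c(Br)c(C(=O)O)c(Br)c1OC | intermediate
3 | 2,6-dibromo-3,4,5-trimethoxybenzoyl chloride | COc1c(OC)c(Br)c(C(Cl)=O)c(Br)c1OC | intermediate
4 | 1-[3,4-bis(benzyloxy)phenyl]ethanone | CC(=O)c1ccc(OCc2ccccc2)c(OCc2ccccc2)c1 | starting material
5 | lithium 1-[3,4-bis(benzyloxy)phenyl]ethenolate (enolate of 4) | [Li+].[O-]C(=C)c1ccc(OCc2ccccc2)c(OCc2ccccc2)c1 | intermediate
6 | lithium (Z)-1-[3,4-bis(benzyloxy)phenyl]-3-(2,6-dibromo-3,4,5-trimethoxyphenyl)-3-oxoprop-1-en-1-olate | [Li+].[O-]/C(=C\C(=O)c1c(Br)c(OC)c(OC)c(OC)c1Br)c1ccc(OCc2ccccc2)c(OCc2ccccc2)c1 | intermediate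
7 | 1-[3,4-bis(benzyloxy)phenyl]-3-(2,6-dibromo-3,4,5-trimethoxyphenyl)propane-1,3-dione | COc1c(OC)c(Br)c(C(=O)CC(=O)c2ccc(OCc3ccccc3)c(OCc3ccccc3)c2)c(Br)c1OC | intermediate
8 | potassium (Z)-1-[3,4-bis(benzyloxy)phenyl]-3-(2,6-dibromo-3,4,5-trimethoxyphenyl)-3-oxoprop-1-en-1-olate | [K+].[O-]/C(=C\C(=O)c1c(Br)c(OC)c(OC)c(OC)c1Br)c1ccc(OCc2ccccc2)c(OCc2ccccc2)c1 | intermediate
9 | 2-[3,4-bis(benzyloxy)phenyl]-5-bromo-6,7,8-trimethoxy-4H-chromen-4-one | COc1c(OC)c(Br)c2c(=O)cc(-c3ccc(OCc4ccccc4)c(OCc4ccccc4)c3)oc2c1OC | intermediate
10 | potassium 2-[3,4-bis(benzyloxy)phenyl]-6,7,8-trimethoxy-4-oxo-4H-chromen-5-olate | [K+].COc1c(OC)c([O-])c2c(=O)cc(-c3ccc(OCc4ccccc4)c(OCc4ccccc4)c3)oc2c1OC | intermediate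
11 | 2-[3,4-bis(benzyloxy)phenyl]-5-hydroxy-6,7,8-trimethoxy-4H-chromen-4-one | COc1c(OC)c(O)c2c(=O)cc(-c3ccc(OCc4ccccc4)c(OCc4ccccc4)c3)oc2c1OC | intermediate
12 | sideritiflavone, 2-(3,4-dihydroxyphenyl)-5-hydroxy-6,7,8-trimethoxy-4H-chromen-4-one | COc1c(OC)c(O)c2c(=O)cc(-c3ccc(O)c(O)c3)oc2c1OC | target

**Step count**
Total steps: 6. Longest linear sequence: 6 steps (1 → 2 → 3 → 7 → 9 → 11 → 12); ketone 4 enters at step 3.

**Steps most likely to fail**

Step 5. Hydroxide may open the pyranone at C2 and then cleave the resulting diketone by retro-Claisen fragmentation, or the chelating 5-phenolate may sequester copper so that conversion stalls. The fallback sets out from 9 and avoids free hydroxide. Copper-catalysed C–O coupling with benzyl alcohol (CuI, 3,4,7,8-tetramethyl-1,10-phenanthroline, Cs2CO3, BnOH, toluene, 110 °C) should give 5-(benzyloxy)-2-[3,4-bis(benzyloxy)phenyl]-6,7,8-trimethoxy-4H-chromen-4-one F1. The hydrogenolysis conditions of step 6 then remove all three benzyl groups at once, and the fallback rejoins the route at target 12.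

Step 4. Oxidative addition and closure at the twisted, doubly ortho-substituted aryl bromide may be slow, so that carbonate-induced retro-Claisen cleavage of the diketone or protodebromination takes over at the temperature required. The fallback sets out from 7 and puts the oxygen on ring A first. Twofold hydroxylation of both C–Br bonds under zerovalent palladium catalysis (Pd2(dba)3, tBuXPhos, KOH, dioxane/H2O, 100 °C) should give 1-[3,4-bis(benzyloxy)phenyl]-3-(2,6-dihydroxy-3,4,5-trimethoxyphenyl)propane-1,3-dione F2. Classical acid cyclodehydration (AcOH, cat. H2SO4, 80 °C) then closes ring C at O1–C2 from either of the two equivalent phenols. The fallback rejoins the route at 11 and also replaces step 5; any material that cyclises by O-arylation on the way converges on the same compound.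

Step 3. The enolate may be acylated on oxygen, or attack at the carbonyl flanked by two bromines may be too slow, giving enol ester or recovered ketone. The fallback sets out from 3 and replaces acylation by an aldol addition, which can only form the C–C bond. Reduction of 3 with LiAlH(OtBu)3 (THF, −78 °C) should give 2,6-dibromo-3,4,5-trimethoxybenzaldehyde F3. Addition of lithium enolate 5 (THF, −78 °C) should give racemic 1-[3,4-bis(benzyloxy)phenyl]-3-(2,6-dibromo-3,4,5-trimethoxyphenyl)-3-hydroxypropan-1-one F4. Oxidation of the β-hydroxy ketone with IBX (EtOAc, 75 °C) then returns to the route at diketone 7.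

**Further compounds**
F1 | step 5 | 5-(benzyloxy)-2-[3,4-bis(benzyloxy)phenyl]-6,7,8-trimethoxy-4H-chromen-4-one | COc1c(OC)c(OCc5ccccc5)c2c(=O)cc(-c3ccc(OCc4ccccc4)c(OCc4ccccc4)c3)oc2c1OC
F2 | step 4 | 1-[3,4-bis(benzyloxy)phenyl]-3-(2,6-dihydroxy-3,4,5-trimethoxyphenyl)propane-1,3-dione | COc1c(OC)c(O)c(C(=O)CC(=O)c2ccc(OCc3ccccc3)c(OCc3ccccc3)c2)c(O)c1OC
F3 | step 3 | 2,6-dibromo-3,4,5-trimethoxybenzaldehyde | COc1c(OC)c(Br)c(C=O)c(Br)c1OC
F4 | step 3 | (±)-1-[3,4-bis(benzyloxy)phenyl]-3-(2,6-dibromo-3,4,5-trimethoxyphenyl)-3-hydroxypropan-1-one | COc1c(OC)c(Br)c(C(O)CC(=O)c2ccc(OCc3ccccc3)c(OCc3ccccc3)c2)c(Br)c1OC
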